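**Retrosynthetic overview**

1. Numbering: decalin carbons C1–C10 (ring A = C1–C5 and C10; ring B = C5–C10); C11 is the methylene on C4; C12, C13 and C14 are the methyls on C5, C8 and C9; C15 is the CH2 between C9 and the quinone.
2. The plan rests on ring A: C10 (H) and quaternary C5 (C12) are the β- and α-carbons of 2-methylcyclohex-2-enone, C4 is its carbonyl (later C4=C11), and the bonds these two carbons send into ring B (C10–C9, C5–C6) are trans, as when an enolate is trapped anti to a new β-substituent.
3. Late disconnections: hydroxyquinone from the tetramethoxyarene (oxidative demethylation, selective hydrolysis); C4=C11 from the C4 ketone; ring B through the C8–C9 bond, by 6-exo closure of a C8 radical onto the styrene carbon C9.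
4. Key disconnection: C9–C10 and C5–C6 in one operation, by copper/phosphoramidite-catalysed conjugate addition of the alkenylalane from bromide 5 to enone 6 and Michael trapping of the enolate with the silylated vinyl ketone 7; 5 comes from 1,2,4,5-tetramethoxybenzene in three steps.
5. Ring order: ring A is bought with 6, ring B is closed in step 7, the quinone is unveiled last.

Key step: step 4

Assumption: 3-(trimethylsilyl)but-3-en-2-one (7), the α-silylated form of methyl vinyl ketone, is taken as a purchased reagent; silicon is an activating group that is lost in the work-up of step 4.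
Remark on the chemistry: the alkenyl unit is carried as the isomer with the aryl ring cis to the metal-bearing carbon (later cis to C10), because only a cis aryl group makes allylic 1,3-strain fix the C10–C9 rotamer that the ring-B closure needs.

**Route**

Step 1
Reactants: 1 1,2,4,5-tetramethoxybenzene
Product: 3 2,3,5,6-tetramethoxybenzaldehyde, via aryllithium 2 (not isolated)
Conditions: n-BuLi, TMEDA, THF, 0 °C; DMF, 0 °C to rt; aq. HCl
Reagents that add atoms: N,N-dimethylformamide, CN(C)C=O
Why: Directed ortho-metalation removes one of the two equivalent ring hydrogens, each flanked by two methoxy groups, and the aryllithium is formylated by DMF.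

Step 2
Reactants: 3 2,3,5,6-tetramethoxybenzaldehyde
Product: 4 3-(2,2-dibromoethenyl)-1,2,4,5-tetramethoxybenzene
Conditions: CBr4, PPh3, CH2Cl2, 0 °C
Reagents that add atoms: carbon tetrabromide, BrC(Br)(Br)Br
Why: Ramirez dibromo-olefination (first stage of the Corey–Fuchs sequence), a Wittig reaction of Ph3P=CBr2 that tolerates hindered, electron-rich benzaldehydes.

Step 3
Reactants: 4 3-(2,2-dibromoethenyl)-1,2,4,5-tetramethoxybenzene
Product: 5 3-[(Z)-2-bromoprop-1-en-1-yl]-1,2,4,5-tetramethoxybenzene (bromine cis to the aryl ring)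
Conditions: Me2Zn, PdCl2(DPEphos) (5 mol %), THF, 0 °C to rt
Reagents that add atoms: dimethylzinc, C[Zn]C
Why: Trans-selective Negishi coupling: zerovalent palladium inserts into the less hindered C–Br bond trans to the aryl ring and methyl replaces that bromine with retention, so the remaining bromine stays cis to the aryl ring.

Step 4
Reactants: 5 3-[(Z)-2-bromoprop-1-en-1-yl]-1,2,4,5-tetramethoxybenzene, 6 2-methylcyclohex-2-en-1-one, 7 3-(trimethylsilyl)but-3-en-2-one
Product: 13 (2R,3R)-2-methyl-2-(3-oxobutyl)-3-[(Z)-1-(2,3,5,6-tetramethoxyphenyl)prop-1-en-2-yl]cyclohexan-1-one, via alkenyllithium 8 (not isolated), via alkenyldimethylalane 9 (not isolated), via aluminium enolate 10 (not isolated), via adduct enolate 11 (not isolated), via silyl diketone 12 (not isolated)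
Conditions: 5, t-BuLi (2 equiv), Et2O, −78 °C; Me2AlCl, −78 to −30 °C; 6, copper thiophene-2-carboxylate (CuTC, 5 mol %), BINOL-derived phosphoramidite with a bis(1-phenylethyl)amino group (10 mol %, antipode chosen for (R) at C10), Et2O, −30 °C; 7, −30 to 0 °C; 1 M aq. HCl, THF, 0 °C
Reagents that add atoms: none
Why: Bromine–lithium exchange with retention and transmetalation give alane 9, whose alkenyl group passes to copper; the chiral copper–phosphoramidite complex delivers it to C10 of 6 through a π-complex and a trivalent copper intermediate, and reductive elimination leaves the dimethylaluminium enolate 10, which adds through an aluminium-bridged transition state to the vinyl ketone 7 (Michael addition), the silyl group stabilising the new enolate and stopping further addition before acid work-up removes silicon. The closest known reactions are the CuTC/phosphoramidite conjugate addition of alkenylalanes and of trialkylalanes to cyclic enones with trapping of the aluminium enolate, and the Michael addition of preformed enolates to α-silyl vinyl ketones used in Robinson annulations. No ring is closed; the step forms C9–C10 and C5–C6. C10 is set by the ligand on copper, and C5 by approach of 7 to the enolate face anti to the new C10 alkenyl group, which gives the trans relation of the two ring-B bonds. The step needs alkenyl rather than methyl transfer from aluminium (sp2 groups migrate first), retention of the alkene geometry (the alkenyl metals are configurationally stable at low temperature) and C–C bond formation at the fully substituted enolate carbon, the only nucleophilic carbon of 10.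

Step 5
Reactants: 13 (2R,3R)-2-methyl-2-(3-oxobutyl)-3-[(Z)-1-(2,3,5,6-tetramethoxyphenyl)prop-1-en-2-yl]cyclohexan-1-one
Product: 14 (2R,3R)-2-(3-hydroxybutyl)-2-methyl-3-[(Z)-1-(2,3,5,6-tetramethoxyphenyl)prop-1-en-2-yl]cyclohexan-1-ol (epimers at both carbinol carbons)
Conditions: LiAlH4, THF, 0 °C to rt; H2O
Reagents that add atoms: none
Why: Hydride reduction of both ketones, with no selectivity required because both carbinol carbons become trigonal again later (C8 as a radical, C4 as a ketone), and with C5 and C10 untouched.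

Step 6
Reactants: 14 (2R,3R)-2-(3-hydroxybutyl)-2-methyl-3-[(Z)-1-(2,3,5,6-tetramethoxyphenyl)prop-1-en-2-yl]cyclohexan-1-ol
Product: 15 O-phenyl thionocarbonate of 14 at the side-chain (C8) hydroxyl, ring (C4) hydroxyl free
Conditions: PhOC(S)Cl (1.1 equiv), pyridine, CH2Cl2, 0 °C
Reagents that add atoms: O-phenyl chlorothionoformate, S=C(Cl)Oc1ccccc1
Why: Thioacylation to a Barton–McCombie precursor should occur at the side-chain carbinol, flanked only by CH3 and CH2, well before the ring carbinol next to quaternary C5.

Step 7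
Reactants: 15 O-phenyl thionocarbonate of 14 at the side-chain hydroxyl
Product: 16 (4aR,5S,6R,8aR)-5,6,8a-trimethyl-5-[(2,3,5,6-tetramethoxyphenyl)methyl]decahydronaphthalen-1-ol (C1 epimers)
Conditions: Bu3SnH (syringe pump, 8 h), AIBN, toluene (0.002 M), 110 °C
Reagents that add atoms: none
Why: Barton–McCombie fragmentation gives the secondary C8 radical, which closes 6-exo-trig onto C9 through a chair transition state on the ring-A conformer with C6 and C9 equatorial: C13 sits equatorial (sets C8), allylic 1,3-strain from the cis aryl group holds C10–H in the alkene plane so that C8 enters from the C5 side with C15 equatorial and C14 axial (sets C9), and the benzylic C15 radical takes hydrogen from the stannane, whose slow addition should let closure outrun reduction.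

Step 8
Reactants: 16 (4aR,5S,6R,8aR)-5,6,8a-trimethyl-5-[(2,3,5,6-tetramethoxyphenyl)methyl]decahydronaphthalen-1-ol
Product: 17 (4aR,5S,6R,8aR)-5,6,8a-trimethyl-5-[(2,3,5,6-tetramethoxyphenyl)methyl]octahydronaphthalen-1(2H)-one
Conditions: Dess–Martin periodinane, CH2Cl2, rt
Reagents that add atoms: none
Why: Dess–Martin oxidation converts both carbinol epimers to the one C4 ketone, and no stereocentre can epimerise because C5 is quaternary and C3 is CH2.

Step 9
Reactants: 17 (4aR,5S,6R,8aR)-5,6,8a-trimethyl-5-[(2,3,5,6-tetramethoxyphenyl)methyl]octahydronaphthalen-1(2H)-one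
Product: 18 3-{[(1S,2R,4aR,8aR)-1,2,4a-trimethyl-5-methylidenedecahydronaphthalen-1-yl]methyl}-1,2,4,5-tetramethoxybenzene
Conditions: Ph3PCH3Br, KOt-Bu, toluene, 90 °C
Reagents that add atoms: methyltriphenylphosphonium bromide, C[P+](c1ccccc1)(c1ccccc1)c1ccccc1.[Br-]
Why: Wittig methylenation with the small, salt-free ylide at elevated temperature is the standard way to convert a ketone next to a quaternary carbon into C4=C11.

Step 10
Reactants: 18 3-{[(1S,2R,4aR,8aR)-1,2,4a-trimethyl-5-methylidenedecahydronaphthalen-1-yl]methyl}-1,2,4,5-tetramethoxybenzene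
Product: 19 2,5-dimethoxy-3-{[(1S,2R,4aR,8aR)-1,2,4a-trimethyl-5-methylidenedecahydronaphthalen-1-yl]methyl}cyclohexa-2,5-diene-1,4-dione
Conditions: (NH4)2Ce(NO3)6, MeCN/H2O, 0 °C
Reagents that add atoms: water, O
Why: Oxidative demethylation by ceric ammonium nitrate (arene radical cation, attack of water, loss of methanol) across a para pair of methoxy groups, either pair giving the same quinone by the symmetry of the arene, while the isolated alkene is not oxidised in the cold.

Step 11
Reactants: 19 2,5-dimethoxy-3-{[(1S,2R,4aR,8aR)-1,2,4a-trimethyl-5-methylidenedecahydronaphthalen-1-yl]methyl}cyclohexa-2,5-diene-1,4-dione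
Product: 20 2-hydroxy-5-methoxy-3-{[(1S,2R,4aR,8aR)-1,2,4a-trimethyl-5-methylidenedecahydronaphthalen-1-yl]methyl}cyclohexa-2,5-diene-1,4-dione
Conditions: KOH, MeOH/H2O, rt; aq. HCl
Reagents that add atoms: potassium hydroxide, [K+].[OH-]
Why: Addition–elimination hydrolysis of a vinylogous ester should occur at the methoxy group beside the alkyl substituent, which is twisted out of conjugation and more electrophilic, and stops after one hydrolysis because the hydroxyquinone anion is deactivated; base is chosen so that the exocyclic alkene does not migrate.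

**Compound list**

1 | 1,2,4,5-tetramethoxybenzene | COc1cc(OC)c(OC)cc1OC | starting material
2 | (2,3,5,6-tetramethoxyphenyl)lithium | [Li]c1c(OC)c(OC)cc(OC)c1OC | intermediate
3 | 2,3,5,6-tetramethoxybenzaldehyde | O=Cc1c(OC)c(OC)cc(OC)c1OC | intermediate
4 | 3-(2,2-dibromoethenyl)-1,2,4,5-tetramethoxybenzene | BrC(Br)=Cc1c(OC)c(OC)cc(OC)c1OC | intermediate
5 | 3-[(Z)-2-bromoprop-1-en-1-yl]-1,2,4,5-tetramethoxybenzene | C/C(Br)=C/c1c(OC)c(OC)cc(OC)c1OC | intermediate
6 | 2-methylcyclohex-2-en-1-one | CC1=CCCCC1=O | starting material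
7 | 3-(trimethylsilyl)but-3-en-2-one | CC(=O)C(=C)[Si](C)(C)C | starting material
8 | [(E)-1-(2,3,5,6-tetramethoxyphenyl)prop-1-en-2-yl]lithium (lithium cis to the aryl ring) | C/C([Li])=C/c1c(OC)c(OC)cc(OC)c1OC | intermediate
9 | dimethyl[(Z)-1-(2,3,5,6-tetramethoxyphenyl)prop-1-en-2-yl]alane (aluminium cis to the aryl ring) | C/C(=C/c1c(OC)c(OC)cc(OC)c1OC)[Al](C)C | intermediate
10 | dimethyl({(3R)-2-methyl-3-[(Z)-1-(2,3,5,6-tetramethoxyphenyl)prop-1-en-2-yl]cyclohex-1-en-1-yl}oxy)alane | CC1=C(O[Al](C)C)CCC[C@@H]1/C(C)=C\c1c(OC)c(OC)cc(OC)c1OC | intermediate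
11 | dimethylaluminium enolate of the Michael adduct (enolate of the silyl ketone arm; ring ketone free) | CC(O[Al](C)C)=C(C[C@@]1(C)C(=O)CCC[C@@H]1/C(C)=C\c1c(OC)c(OC)cc(OC)c1OC)[Si](C)(C)C | intermediate
12 | (2R,3R)-2-methyl-2-[3-oxo-2-(trimethylsilyl)butyl]-3-[(Z)-1-(2,3,5,6-tetramethoxyphenyl)prop-1-en-2-yl]cyclohexan-1-one (epimers at the silyl-bearing carbon) | CC(=O)C(C[C@@]1(C)C(=O)CCC[C@@H]1/C(C)=C\c1c(OC)c(OC)cc(OC)c1OC)[Si](C)(C)C | intermediate
13 | (2R,3R)-2-methyl-2-(3-oxobutyl)-3-[(Z)-1-(2,3,5,6-tetramethoxyphenyl)prop-1-en-2-yl]cyclohexan-1-one | CC(=O)CC[C@@]1(C)C(=O)CCC[C@@H]1/C(C)=C\c1c(OC)c(OC)cc(OC)c1OC | intermediate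
14 | (2R,3R)-2-(3-hydroxybutyl)-2-methyl-3-[(Z)-1-(2,3,5,6-tetramethoxyphenyl)prop-1-en-2-yl]cyclohexan-1-ol (epimers at both carbinol carbons) | CC(O)CC[C@@]1(C)C(O)CCC[C@@H]1/C(C)=C\c1c(OC)c(OC)cc(OC)c1OC | intermediate
15 | O-phenyl thionocarbonate of 14 at the side-chain (C8) hydroxyl | CC(OC(=S)Oc1ccccc1)CC[C@@]1(C)C(O)CCC[C@@H]1/C(C)=C\c1c(OC)c(OC)cc(OC)c1OC | intermediate
16 | (4aR,5S,6R,8aR)-5,6,8a-trimethyl-5-[(2,3,5,6-tetramethoxyphenyl)methyl]decahydronaphthalen-1-ol (C1 epimers) | OC1CCC[C@@H]2[C@@](C)(Cc3c(OC)c(OC)cc(OC)c3OC)[C@H](C)CC[C@@]12C | intermediate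
17 | (4aR,5S,6R,8aR)-5,6,8a-trimethyl-5-[(2,3,5,6-tetramethoxyphenyl)methyl]octahydronaphthalen-1(2H)-one | O=C1CCC[C@@H]2[C@@](C)(Cc3c(OC)c(OC)cc(OC)c3OC)[C@H](C)CC[C@@]12C | intermediate
18 | 3-{[(1S,2R,4aR,8aR)-1,2,4a-trimethyl-5-methylidenedecahydronaphthalen-1-yl]methyl}-1,2,4,5-tetramethoxybenzene | C=C1CCC[C@@H]2[C@@](C)(Cc3c(OC)c(OC)cc(OC)c3OC)[C@H](C)CC[C@@]12C | intermediate
19 | 2,5-dimethoxy-3-{[(1S,2R,4aR,8aR)-1,2,4a-trimethyl-5-methylidenedecahydronaphthalen-1-yl]methyl}cyclohexa-2,5-diene-1,4-dione | C=C1CCC[C@@H]2[C@@](C)(CC3=C(OC)C(=O)C=C(OC)C3=O)[C@H](C)CC[C@@]12C | intermediate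
20 | 2-hydroxy-5-methoxy-3-{[(1S,2R,4aR,8aR)-1,2,4a-trimethyl-5-methylidenedecahydronaphthalen-1-yl]methyl}cyclohexa-2,5-diene-1,4-dione | C=C1CCC[C@@H]2[C@@](C)(CC3=C(O)C(=O)C=C(OC)C3=O)[C@H](C)CC[C@@]12C | target

**Step count**

Total: 11 steps. Longest linear sequence: 11 steps (1 to 20); 6 and 7 are bought.

**Steps most likely to fail**

Step 4. The hindered, fully substituted aluminium enolate may not add to the vinyl ketone in the same flask, so that only the protonated conjugate adduct is obtained, or excess alane may consume the vinyl ketone. Fallback: setting out from 5 and 6, the copper-catalysed addition is run alone and enolate 10 is quenched with TMSOTf at −30 °C to the trimethylsilyl enol ether F1, which is isolated. MeLi in THF at 0 °C then releases the lithium enolate F2, which adds to 7 at −78 °C to give the adduct lithium enolate F3. Work-up with dilute HCl leads through 12 back to the route at 13.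

Step 7. The secondary C8 radical may be reduced by the stannane, or may take the carbinol hydrogen from C4, before it closes onto the hindered styrene, whose aryl ring is twisted out of conjugation. Fallback: setting out from diol 14, the side-chain carbinol alone is oxidised (TEMPO cat., PhI(OAc)2, CH2Cl2) to the hydroxy ketone F4. SmI2, HMPA, t-BuOH in THF then closes ring B by 6-exo ketyl–olefin cyclisation to the bicyclic diol F5; the ketyl forms reversibly and has no hydrogen-atom donor to quench it, and the same allylic strain fixes C9. Dess–Martin periodinane oxidises the ring carbinol to the keto alcohol F6, and Burgess reagent dehydrates the tertiary alcohol to the alkene F7. H2 over Pd/C in EtOAc adds hydrogen to C8 from the face away from the axial methyls C12 and C14, which places C13 equatorial and returns to the route at 17.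

Step 3. A second methyl coupling or scrambling of the alkene geometry at palladium may erode the purity of the bromide. Fallback: setting out from aldehyde 3, a Wittig olefination with the bromo ylide Ph3P=C(Br)CH3 (from ethyltriphenylphosphonium bromide, n-BuLi, Br2, then a second equivalent of n-BuLi, THF, −78 °C), a reaction that places the halogen cis to the aldehyde-derived group, returns directly to the route at 5.

**Further compounds**

F1 | step 4 | trimethyl({(3R)-2-methyl-3-[(Z)-1-(2,3,5,6-tetramethoxyphenyl)prop-1-en-2-yl]cyclohex-1-en-1-yl}oxy)silane | CC1=C(O[Si](C)(C)C)CCC[C@@H]1/C(C)=C\c1c(OC)c(OC)cc(OC)c1OC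
F2 | step 4 | lithium (3R)-2-methyl-3-[(Z)-1-(2,3,5,6-tetramethoxyphenyl)prop-1-en-2-yl]cyclohex-1-en-1-olate | CC1=C(O[Li])CCC[C@@H]1/C(C)=C\c1c(OC)c(OC)cc(OC)c1OC
F3 | step 4 | lithium enolate of the Michael adduct (enolate of the silyl ketone arm) | CC(O[Li])=C(C[C@@]1(C)C(=O)CCC[C@@H]1/C(C)=C\c1c(OC)c(OC)cc(OC)c1OC)[Si](C)(C)C
F4 | step 7 | 4-{(1R,6R)-2-hydroxy-1-methyl-6-[(Z)-1-(2,3,5,6-tetramethoxyphenyl)prop-1-en-2-yl]cyclohexyl}butan-2-one (ring carbinol epimers) | CC(=O)CC[C@@]1(C)C(O)CCC[C@@H]1/C(C)=C\c1c(OC)c(OC)cc(OC)c1OC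
F5 | step 7 | bicyclic diol: 16 with an additional tertiary hydroxyl on C8 (epimers at C8 and C4) | OC1CCC[C@@H]2[C@@](C)(Cc3c(OC)c(OC)cc(OC)c3OC)C(C)(O)CC[C@@]12C
F6 | step 7 | keto alcohol: 17 with a tertiary hydroxyl on C8 (C8 epimers) | O=C1CCC[C@@H]2[C@@](C)(Cc3c(OC)c(OC)cc(OC)c3OC)C(C)(O)CC[C@@]12C
F7 | step 7 | alkene: 17 with a C7=C8 double bond | O=C1CCC[C@@H]2[C@@](C)(Cc3c(OC)c(OC)cc(OC)c3OC)C(C)=CC[C@@]12C
F0 | step 3 | none | none
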